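**Plan**
- Retrosynthesis: remove the two benzyl ethers, cut the C2–phenyl bond (conjugate arylation of a chromone), then cut the pyranone at C2 (formylation of an o-hydroxyacetophenone).
- Ring D (D1 C–OMe, D2 C–Me, D3 C=O, D4, D5 C–OH, D6 CMe2) is cut at D5–D6 and D3–D4. The methine lies between arene carbon C8 (ortho to O1) and D4, so O1–C8a–C8–CH(i-Pr)–D4–D5 is a hidden 4-isopropyl-dihydrocoumarin with D5 as lactone carbonyl and D4 as its α-CH2.
- That lactone is cut at C8–CH into a mono-phenol and (E)-4-methylpent-2-enal; the C4a acetyl group (later C4 and C3) is put on the lactone, masked as a silyl enol ether.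
- Forward ring order: arene, temporary lactone ring, ring D (lactone consumed, its oxygen freed), chromone ring, flavanone.
- Stereochemistry: the methine (R) comes from the (R)-prolinol silyl ether catalyst in step 4; C2 (S) comes from the (R)-pyridine–oxazoline ligand on palladium in step 12.

Key step: step 10

Assumption: the vinylogous acid of ring D is written as the enol tautomer of the target SMILES (D3 C=O, D5 C–OH) and its tautomers are treated as one compound. By CIP analysis of that SMILES the methine is R and C2 is S.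

**Route**

Step 1
Reactants: 1 2-methylbenzene-1,3,5-triol
Product: 2 2-methyl-5-{[tri(propan-2-yl)silyl]oxy}benzene-1,3-diol
Conditions: i-Pr3SiCl (1.0 equiv), imidazole, DMF, −20 → 0 °C
Reagents that add atoms: chlorotri(propan-2-yl)silane, CC(C)[Si](Cl)(C(C)C)C(C)C
Why: Silyl ether formation with the bulky chlorosilane should take place at the only hydroxyl without an ortho methyl group, and the minor regioisomer and bis-ether are removed by chromatography and returned to 1 with fluoride.

Step 2
Reactants: 2 2-methyl-5-{[tri(propan-2-yl)silyl]oxy}benzene-1,3-diol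
Product: 3 {[3,5-bis(benzyloxy)-4-methylphenyl]oxy}tri(propan-2-yl)silane
Conditions: BnBr (2.3 equiv), K2CO3, acetone, reflux
Reagents that add atoms: benzyl bromide, BrCc1ccccc1
Why: Williamson ether synthesis on the two remaining phenols under carbonate conditions, which an aryl triisopropylsilyl ether should tolerate and which keep C-benzylation low.

Step 3
Reactants: 3 {[3,5-bis(benzyloxy)-4-methylphenyl]oxy}tri(propan-2-yl)silane
Product: 4 3,5-bis(benzyloxy)-4-methylphenol
Conditions: Bu4NF, AcOH, THF, 0 °C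
Reagents that add atoms: none
Why: Fluoride-induced cleavage of the aryl silyl ether, buffered with acetic acid, frees the one phenol that supplies the lactone oxygen and finally O1.

Step 4
Reactants: 4 3,5-bis(benzyloxy)-4-methylphenol; 5 (2E)-4-methylpent-2-enal
Product: 6 (4R)-5,7-bis(benzyloxy)-6-methyl-4-(propan-2-yl)-3,4-dihydro-2H-chromen-2-ol (both C2 epimers)
Conditions: (R)-2-[diphenyl(trimethylsilyloxy)methyl]pyrrolidine (20 mol %), PhCO2H (20 mol %), toluene, 0 °C → rt
Reagents that add atoms: none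
Why: Iminium-ion catalysed Friedel–Crafts alkylation of the electron-rich phenol at its free ortho carbon followed by hemiacetal formation, in which the diphenyl(silyloxy)methyl group of the (R)-catalyst shields one face of the E-iminium ion so that the arene adds to the opposite face and the methine carbon (C4 of the chroman) should be set as R.

Step 5
Reactants: 6 (4R)-5,7-bis(benzyloxy)-6-methyl-4-(propan-2-yl)-3,4-dihydro-2H-chromen-2-ol
Product: 7 (4R)-5,7-bis(benzyloxy)-6-methyl-4-(propan-2-yl)-3,4-dihydro-2H-chromen-2-one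
Conditions: Dess–Martin periodinane, CH2Cl2, rt
Reagents that add atoms: none
Why: Dess–Martin oxidation of a lactol to the lactone, a neutral reaction that touches neither the benzyl ethers nor the C4 stereocentre.

Step 6
Reactants: 7 (4R)-5,7-bis(benzyloxy)-6-methyl-4-(propan-2-yl)-3,4-dihydro-2H-chromen-2-one
Product: 8 (4R)-8-acetyl-5,7-bis(benzyloxy)-6-methyl-4-(propan-2-yl)-3,4-dihydro-2H-chromen-2-one
Conditions: AcOH, (CF3CO)2O, H3PO4 (cat.), CH2Cl2, 0 °C → rt
Reagents that add atoms: acetic acid, CC(=O)O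
Why: Friedel–Crafts acylation by the mixed acetic trifluoroacetic anhydride at C8, the only free arene position and one activated by two benzyloxy groups, under conditions free of metal halides that would cleave benzyl ethers.

Step 7
Reactants: 8 (4R)-8-acetyl-5,7-bis(benzyloxy)-6-methyl-4-(propan-2-yl)-3,4-dihydro-2H-chromen-2-one
Product: 9 (4R)-5,7-bis(benzyloxy)-8-(1-{[tert-butyl(dimethyl)silyl]oxy}ethenyl)-6-methyl-4-(propan-2-yl)-3,4-dihydro-2H-chromen-2-one
Conditions: t-BuMe2SiOTf (1.2 equiv), Et3N, CH2Cl2, −78 → 0 °C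
Reagents that add atoms: tert-butyldimethylsilyl trifluoromethanesulfonate, CC(C)(C)[Si](C)(C)OS(=O)(=O)C(F)(F)F
Why: Soft enolisation and O-silylation of the methyl ketone (silyl enol ether formation), which is much faster than that of the lactone and removes the acidic methyl hydrogens that would otherwise let a ketone enolate attack the neighbouring aryl ester in step 10.

Step 8
Reactants: 10 methyl 4-methyl-3-oxopentanoate
Product: 11 methyl 2,4-dimethyl-3-oxopentanoate (racemic)
Conditions: MeI (1.05 equiv), K2CO3, acetone, rt → reflux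
Reagents that add atoms: iodomethane, CI
Why: C-alkylation of the β-keto ester enolate, held at the mono-methyl stage by stoichiometry.

Step 9
Reactants: 11 methyl 2,4-dimethyl-3-oxopentanoate
Product: 12 methyl (2E)-3-methoxy-2,4-dimethylpent-2-enoate
Conditions: HC(OMe)3, H2SO4 (cat.), MeOH, 50 °C, then distillation
Reagents that add atoms: trimethyl orthoformate, COC(OC)OC
Why: Acid-catalysed ketalisation with the orthoester and loss of methanol gives the enol ether under equilibrating conditions, which should favour the E isomer with methoxy trans to the ester, and any Z isomer is removed by distillation or chromatography.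

Step 10
Reactants: 9 (4R)-5,7-bis(benzyloxy)-8-(1-{[tert-butyl(dimethyl)silyl]oxy}ethenyl)-6-methyl-4-(propan-2-yl)-3,4-dihydro-2H-chromen-2-one; 12 methyl (2E)-3-methoxy-2,4-dimethylpent-2-enoate
Product: 16 2-{(1R)-1-[3-acetyl-4,6-bis(benzyloxy)-2-hydroxy-5-methylphenyl]-2-methylpropyl}-3-hydroxy-5-methoxy-4,4,6-trimethylcyclohexa-2,5-dien-1-one, via lithium dienolate 13 (not isolated), via open-chain keto ester 14 (not isolated), via silyl enol ether dienone 15 (not isolated)
Conditions: 12 (3.0 equiv), LiN(i-Pr)2 (3.0 equiv), THF–DMPU, −78 °C; then 9, −78 → −20 °C; KOt-Bu (3 equiv), −20 °C → rt; Bu4NF, 0 °C; 1 M HCl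
Reagents that add atoms: none
Why: LiN(i-Pr)2, guided by the ester carbonyl, removes the cis γ-hydrogen of the isopropyl group of 12 to give dienolate 13, whose γ-carbon attacks the aryl-ester carbonyl of lactone 9 (or the ketene that 9 gives by loss of aryloxide), so that the lactone opens to the phenoxide of ketone 14 and the D5–D6 bond is made. Excess base turns 14 into the enolate at its only enolisable carbon, the CH2 beside the methine, and KOt-Bu drives its attack on the ester carbonyl, a 6-exo-trig Dieckmann condensation that forms the D3–D4 bond and ring D as the stabilised diketonate of 15; fluoride then removes the silyl group and acid gives 16. The closest known reactions are the γ-acylation of lithium dienolates of 3-alkoxy-2-enoates by esters and lactones (vinylogous Claisen condensation) and the Dieckmann closure of δ-keto esters to cyclohexane-1,3-diones. No stereocentre is formed, and the methine, which is β to the new ketone and carries no acidic hydrogen, should keep its R configuration. The step needs γ- over α-acylation, secured by the 3-methoxy group because only γ-attack keeps the enol ether conjugated with the ester, and C- over O-cyclisation, secured because an enol lactone formed through oxygen is reopened by alkoxide and drains into the diketonate as the thermodynamic sink. The E geometry of 12 holds the ester cis to the new acyl arm so that the chain can close, and the silyl enol ether and benzyl ethers are inert to the bases.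

Step 11
Reactants: 16 2-{(1R)-1-[3-acetyl-4,6-bis(benzyloxy)-2-hydroxy-5-methylphenyl]-2-methylpropyl}-3-hydroxy-5-methoxy-4,4,6-trimethylcyclohexa-2,5-dien-1-one
Product: 18 5,7-bis(benzyloxy)-8-[(1R)-1-(2-hydroxy-4-methoxy-3,3,5-trimethyl-6-oxocyclohexa-1,4-dien-1-yl)-2-methylpropyl]-6-methyl-4H-chromen-4-one, via 2-hydroxychroman-4-one 17 (not isolated)
Conditions: NaH (5 equiv), HCO2Me, THF, 0 °C → rt; AcOH; then TsOH·H2O (cat.), toluene, 40 °C
Reagents that add atoms: methyl formate, COC=O
Why: Claisen formylation of the methyl ketone as its polyanion (ring D is protected as its diketonate and methoxide exchange at D1 is degenerate) gives the β-keto aldehyde, which closes to hemiacetal 17 and is dehydrated by acid, the classical formate route to chromones.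

Step 12
Reactants: 18 5,7-bis(benzyloxy)-8-[(1R)-1-(2-hydroxy-4-methoxy-3,3,5-trimethyl-6-oxocyclohexa-1,4-dien-1-yl)-2-methylpropyl]-6-methyl-4H-chromen-4-one; 19 phenylboronic acid
Product: 20 (2S)-5,7-bis(benzyloxy)-8-[(1R)-1-(2-hydroxy-4-methoxy-3,3,5-trimethyl-6-oxocyclohexa-1,4-dien-1-yl)-2-methylpropyl]-6-methyl-2-phenyl-2,3-dihydro-4H-chromen-4-one
Conditions: Pd(OCOCF3)2 (10 mol %), (R)-4-tert-butyl-2-(pyridin-2-yl)-4,5-dihydro-1,3-oxazole (12 mol %), NH4PF6 (30 mol %), H2O (5 equiv), ClCH2CH2Cl, 60 °C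
Reagents that add atoms: none
Why: Palladium-catalysed asymmetric conjugate addition of an arylboronic acid to a chromone, in which the tert-butyl group of the pyridine–oxazoline ligand directs phenyl to one face of C2, the (R)-ligand being the one expected by analogy with cyclic enones to give 2S (to be confirmed on a simple 5,7-bis(benzyloxy)chromone), while the non-basic medium prevents ring-opening of the flavanone.

Step 13
Reactants: 20 (2S)-5,7-bis(benzyloxy)-8-[(1R)-1-(2-hydroxy-4-methoxy-3,3,5-trimethyl-6-oxocyclohexa-1,4-dien-1-yl)-2-methylpropyl]-6-methyl-2-phenyl-2,3-dihydro-4H-chromen-4-one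
Product: 21 (2S)-5,7-dihydroxy-8-[(1R)-1-(2-hydroxy-4-methoxy-3,3,5-trimethyl-6-oxocyclohexa-1,4-dien-1-yl)-2-methylpropyl]-6-methyl-2-phenyl-2,3-dihydro-4H-chromen-4-one
Conditions: H2 (1 atm), Pd/C, EtOAc, rt
Reagents that add atoms: none
Why: Hydrogenolysis of the two aryl benzyl ethers over Pd/C under neutral conditions, stopped after two equivalents of H2 so that the aryl ketone, both stereocentres and the tetrasubstituted enol ether of ring D should remain.

**Compound list**

1 | 2-methylbenzene-1,3,5-triol | Cc1c(O)cc(O)cc1O | starting material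
2 | 2-methyl-5-{[tri(propan-2-yl)silyl]oxy}benzene-1,3-diol | Cc1c(O)cc(O[Si](C(C)C)(C(C)C)C(C)C)cc1O | intermediate
3 | {[3,5-bis(benzyloxy)-4-methylphenyl]oxy}tri(propan-2-yl)silane | Cc1c(OCc2ccccc2)cc(O[Si](C(C)C)(C(C)C)C(C)C)cc1OCc1ccccc1 | intermediate
4 | 3,5-bis(benzyloxy)-4-methylphenol | Cc1c(OCc2ccccc2)cc(O)cc1OCc1ccccc1 | intermediate
5 | (2E)-4-methylpent-2-enal | CC(C)/C=C/C=O | starting material
6 | (4R)-5,7-bis(benzyloxy)-6-methyl-4-(propan-2-yl)-3,4-dihydro-2H-chromen-2-ol (C2 epimers) | OC1C[C@@H](c2c(OCc3ccccc3)c(C)c(OCc3ccccc3)cc2O1)C(C)C | intermediate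
7 | (4R)-5,7-bis(benzyloxy)-6-methyl-4-(propan-2-yl)-3,4-dihydro-2H-chromen-2-one | O=C1C[C@@H](c2c(OCc3ccccc3)c(C)c(OCc3ccccc3)cc2O1)C(C)C | intermediate
8 | (4R)-8-acetyl-5,7-bis(benzyloxy)-6-methyl-4-(propan-2-yl)-3,4-dihydro-2H-chromen-2-one | O=C1C[C@@H](c2c(OCc3ccccc3)c(C)c(OCc3ccccc3)c(C(C)=O)c2O1)C(C)C | intermediate
9 | (4R)-5,7-bis(benzyloxy)-8-(1-{[tert-butyl(dimethyl)silyl]oxy}ethenyl)-6-methyl-4-(propan-2-yl)-3,4-dihydro-2H-chromen-2-one | O=C1C[C@@H](c2c(OCc3ccccc3)c(C)c(OCc3ccccc3)c(C(=C)O[Si](C)(C)C(C)(C)C)c2O1)C(C)C | intermediate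
10 | methyl 4-methyl-3-oxopentanoate | COC(=O)CC(=O)C(C)C | starting material
11 | methyl 2,4-dimethyl-3-oxopentanoate (racemic) | COC(=O)C(C)C(=O)C(C)C | intermediate
12 | methyl (2E)-3-methoxy-2,4-dimethylpent-2-enoate | COC(=O)/C(C)=C(/OC)C(C)C | intermediate
13 | lithium 1,3-dimethoxy-2,4-dimethylpenta-1,3-dien-1-olate | [Li+].[O-]C(OC)=C(C)C(OC)=C(C)C | intermediate
14 | methyl (2E,7R)-7-[2,4-bis(benzyloxy)-5-(1-{[tert-butyl(dimethyl)silyl]oxy}ethenyl)-6-hydroxy-3-methylphenyl]-3-methoxy-2,4,4,8-trimethyl-5-oxonon-2-enoate | COC(=O)/C(C)=C(/OC)C(C)(C)C(=O)C[C@@H](c1c(OCc2ccccc2)c(C)c(OCc2ccccc2)c(C(=C)O[Si](C)(C)C(C)(C)C)c1O)C(C)C | intermediate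
15 | 2-{(1R)-1-[2,4-bis(benzyloxy)-5-(1-{[tert-butyl(dimethyl)silyl]oxy}ethenyl)-6-hydroxy-3-methylphenyl]-2-methylpropyl}-3-hydroxy-5-methoxy-4,4,6-trimethylcyclohexa-2,5-dien-1-one | COC1=C(C)C(=O)C([C@@H](c2c(OCc3ccccc3)c(C)c(OCc3ccccc3)c(C(=C)O[Si](C)(C)C(C)(C)C)c2O)C(C)C)=C(O)C1(C)C | intermediate
16 | 2-{(1R)-1-[3-acetyl-4,6-bis(benzyloxy)-2-hydroxy-5-methylphenyl]-2-methylpropyl}-3-hydroxy-5-methoxy-4,4,6-trimethylcyclohexa-2,5-dien-1-one | COC1=C(C)C(=O)C([C@@H](c2c(OCc3ccccc3)c(C)c(OCc3ccccc3)c(C(C)=O)c2O)C(C)C)=C(O)C1(C)C | intermediate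
17 | 5,7-bis(benzyloxy)-2-hydroxy-8-[(1R)-1-(2-hydroxy-4-methoxy-3,3,5-trimethyl-6-oxocyclohexa-1,4-dien-1-yl)-2-methylpropyl]-6-methyl-2,3-dihydro-4H-chromen-4-one (C2 epimers) | COC1=C(C)C(=O)C([C@@H](c2c(OCc3ccccc3)c(C)c(OCc3ccccc3)c3C(=O)CC(O)Oc23)C(C)C)=C(O)C1(C)C | intermediate
18 | 5,7-bis(benzyloxy)-8-[(1R)-1-(2-hydroxy-4-methoxy-3,3,5-trimethyl-6-oxocyclohexa-1,4-dien-1-yl)-2-methylpropyl]-6-methyl-4H-chromen-4-one | COC1=C(C)C(=O)C([C@@H](c2c(OCc3ccccc3)c(C)c(OCc3ccccc3)c3c(=O)ccoc23)C(C)C)=C(O)C1(C)C | intermediate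
19 | phenylboronic acid | OB(O)c1ccccc1 | starting material
20 | (2S)-5,7-bis(benzyloxy)-8-[(1R)-1-(2-hydroxy-4-methoxy-3,3,5-trimethyl-6-oxocyclohexa-1,4-dien-1-yl)-2-methylpropyl]-6-methyl-2-phenyl-2,3-dihydro-4H-chromen-4-one | COC1=C(C)C(=O)C([C@@H](c2c(OCc4ccccc4)c(C)c(OCc5ccccc5)c3c2O[C@H](c6ccccc6)CC3=O)C(C)C)=C(O)C1(C)C | intermediate
21 | (2S)-5,7-dihydroxy-8-[(1R)-1-(2-hydroxy-4-methoxy-3,3,5-trimethyl-6-oxocyclohexa-1,4-dien-1-yl)-2-methylpropyl]-6-methyl-2-phenyl-2,3-dihydro-4H-chromen-4-one | COC1=C(C)C(=O)C([C@@H](c2c(O)c(C)c(O)c3c2O[C@H](c2ccccc2)CC3=O)C(C)C)=C(O)C1(C)C | target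

**Count and risks**

Total step count: 13. Longest linear sequence: 11 steps (steps 1–7 and 10–13).

Steps most likely to fail:

1. Step 10. Removal of the tertiary γ-hydrogen may be slow, and the hindered dienolate may take a proton from the lactone α-CH2 faster than it attacks the carbonyl, so that the lactone drains through its ketene into a diisopropylamide. The fallback sets out from 9. Ring-opening with MeNH(OMe)·HCl and i-PrMgCl (THF, −20 °C) should give the N-methoxy-N-methylamide (3R)-3-[2,4-bis(benzyloxy)-5-(1-{[tert-butyl(dimethyl)silyl]oxy}ethenyl)-6-hydroxy-3-methylphenyl]-N-methoxy-N,4-dimethylpentanamide F1. As its phenoxide, F1 acylates dienolate 13 (3 equiv, −78 → 0 °C); it has no aryloxide to lose, so no ketene can form, and the N-methoxy chelate holds the adduct until work-up. This releases keto ester 14, now isolated. KOt-Bu in THF, then Bu4NF and acid, should close ring D and come back to the route at 16.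

2. Step 12. The acidic enol of ring D may bind divalent palladium and stop turnover, or the large C8 substituent may erode facial selectivity at C2. The fallback sets out from 16. Claisen–Schmidt condensation with benzaldehyde (KOH, MeOH) should give the 2′-hydroxychalcone 2-{(1R)-1-[4,6-bis(benzyloxy)-2-hydroxy-5-methyl-3-((2E)-3-phenylprop-2-enoyl)phenyl]-2-methylpropyl}-3-hydroxy-5-methoxy-4,4,6-trimethylcyclohexa-2,5-dien-1-one F2. NaOAc in MeOH at reflux closes the pyranone by oxa-Michael addition to 20 and its (2R)-epimer F3. These are diastereomers because the methine is fixed, so they are separated by chromatography, and F3 is returned to the equilibrium through F2 with base. The sequence comes back to the route at 20.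

3. Step 4. C-alkylation at the crowded ortho carbon may be slow relative to reversible O-addition, and facial selectivity with the β-branched enal may be poor. The fallback sets out from 4 and 10. Pechmann condensation (CF3CO2H, CH2Cl2, rt) should give the coumarin 5,7-bis(benzyloxy)-6-methyl-4-(propan-2-yl)-2H-chromen-2-one F4. Asymmetric conjugate reduction with copper hydride (Cu(OAc)2, 5,5′-bis{bis[3,5-di-tert-butyl-4-methoxyphenyl]phosphanyl}-4,4′-bi-1,3-benzodioxole, (EtO)2MeSiH, t-BuOH, toluene), with the ligand enantiomer chosen so that hydride adds to the face giving 4R, comes back to the route at 7.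

**Further compounds**

F1 | step 10 | (3R)-3-[2,4-bis(benzyloxy)-5-(1-{[tert-butyl(dimethyl)silyl]oxy}ethenyl)-6-hydroxy-3-methylphenyl]-N-methoxy-N,4-dimethylpentanamide | CON(C)C(=O)C[C@@H](c1c(OCc2ccccc2)c(C)c(OCc2ccccc2)c(C(=C)O[Si](C)(C)C(C)(C)C)c1O)C(C)C
F2 | step 12 | 2-{(1R)-1-[4,6-bis(benzyloxy)-2-hydroxy-5-methyl-3-((2E)-3-phenylprop-2-enoyl)phenyl]-2-methylpropyl}-3-hydroxy-5-methoxy-4,4,6-trimethylcyclohexa-2,5-dien-1-one | COC1=C(C)C(=O)C([C@@H](c2c(OCc3ccccc3)c(C)c(OCc3ccccc3)c(C(=O)/C=C/c3ccccc3)c2O)C(C)C)=C(O)C1(C)C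
F3 | step 12 | (2R)-5,7-bis(benzyloxy)-8-[(1R)-1-(2-hydroxy-4-methoxy-3,3,5-trimethyl-6-oxocyclohexa-1,4-dien-1-yl)-2-methylpropyl]-6-methyl-2-phenyl-2,3-dihydro-4H-chromen-4-one | COC1=C(C)C(=O)C([C@@H](c2c(OCc4ccccc4)c(C)c(OCc5ccccc5)c3c2O[C@@H](c6ccccc6)CC3=O)C(C)C)=C(O)C1(C)C
F4 | step 4 | 5,7-bis(benzyloxy)-6-methyl-4-(propan-2-yl)-2H-chromen-2-one | O=c1cc(C(C)C)c2c(OCc3ccccc3)c(C)c(OCc3ccccc3)cc2o1
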